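**Strategy.** Everything rests on making ring C (C8, C9, C11, C12, C13, C14) one carbon short and closing ring D in the same operation that enlarges it. The precursor is a cyclopentane (C8, C9, C11, C13, C14) fused to the spirolactone, carrying a siloxycyclopropane on C11–C13 (C12) and a propargyl group on C8. Oxidation opens the C11–C13 bond: the ring grows to the cyclohexanone (C11 ketone) and the C13 radical closes onto the alkyne, giving the bicyclo[3.2.1]octane with the C16 exo-methylene. The step exploits the 1,3-relation between the C11 oxygen and the bridgehead C13 of ring C, and that of C13 and C8.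

Key step: step 14

Remark on numbering: atoms carry ent-kaurane numbers (C1–C20); β is the face of ring A that bears the C4 methyl and H5, α the face that bears C19, C6 and C20.
Assumption: the (R)-oxazaborolidinium catalyst of step 2 is taken to give the (1S,6R) adduct; if the sense of induction is the opposite, the (S)-catalyst is used.

Step 1
Reactants: 1 methyl (E)-4-oxopent-2-enoate
Product: 2 methyl (2E)-4-(triisopropylsilyloxy)penta-2,4-dienoate
Conditions: TIPSOTf, Et3N, CH2Cl2, 0 °C
Reagents that add atoms: triisopropylsilyl trifluoromethanesulfonate, CC(C)[Si](C(C)C)(C(C)C)OS(=O)(=O)C(F)(F)F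
Why: Soft enolisation of the methyl ketone (the only enolisable position) gives the 2-siloxy diene by O-silylation.

Step 2
Reactants: 2 methyl (2E)-4-(triisopropylsilyloxy)penta-2,4-dienoate; 3 methacrolein
Product: 4 methyl (1S,6R)-6-formyl-6-methyl-3-(triisopropylsilyloxy)cyclohex-2-ene-1-carboxylate
Conditions: (R)-3,3-diphenyl-1-(2-methylphenyl)tetrahydro-1H,3H-pyrrolo[1,2-c][1,3,2]oxazaborole·HN(SO2CF3)2 (20 mol %), CH2Cl2, −78 → −40 °C
Reagents that add atoms: none
Why: Catalytic enantioselective Diels–Alder reaction with a CBS-type cationic oxazaborolidine: the CH2 terminus of the siloxy diene bonds to the β-carbon of methacrolein (para orientation), the endo formyl group gives the cis pair C19-formyl/C6-ester, and the catalyst face sets C4 and C5.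

Step 3
Reactants: 4 Diels–Alder adduct
Product: 6 cis-fused 6,19-lactone with the C1(OTIPS)=C10 enol ether, via hydroxy ester 5 (not isolated)
Conditions: NaBH4, MeOH, 0 °C → rt
Reagents that add atoms: none
Why: Chemoselective aldehyde reduction followed by lactonisation of the C19 alkoxide onto the cis ester; no new stereocentre.

Step 4
Reactants: 6 lactone silyl enol ether
Product: 8 α-formyl ketone (hydroxymethylene tautomer), via β-keto acetal 7 (not isolated)
Conditions: HC(OMe)3, BF3·OEt2, CH2Cl2, −78 → −20 °C; then 1 M HCl, THF, rt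
Reagents that add atoms: trimethyl orthoformate, COC(OC)OC; water, O
Why: Mukaiyama-type alkylation of the silyl enol ether by the dimethoxycarbenium ion occurs only at C10, and acetal hydrolysis frees the 2-formyl ketone (regiospecific formylation).

Step 5
Reactants: 8 α-formyl ketone; 9 methyl acrylate
Product: 10 keto aldehyde ester with quaternary C10 (C20 formyl α; C9–C8–C7 ester chain β)
Conditions: DBU (20 mol %), MeCN, 0 °C → rt
Reagents that add atoms: none
Why: Michael addition of the 2-formyl ketone enolate; the acrylate enters C10 on the convex β face of the cis-fused bicycle, anti to the axial C19 methylene, which sets the quaternary centre.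

Step 6
Reactants: 10 keto aldehyde ester
Product: 12 1β-hydroxy spirolactone (7,20-lactone and 6,19-lactone), via diol ester 11 (not isolated)
Conditions: Me4NBH(OAc)3 (5 equiv), AcOH–MeCN, −20 °C → rt; aq. Rochelle salt; then camphorsulfonic acid (cat.), CH2Cl2, rt
Reagents that add atoms: none
Why: The aldehyde is reduced first and the C20–O–B–H species delivers hydride to the α face of the C1 ketone (Evans–Saksena directed reduction), giving the 1β alcohol trans to C20; the primary C20 hydroxyl then lactonises onto the ester faster than the hindered secondary one.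

Step 7
Reactants: 12 1β-hydroxy spirolactone
Product: 13 1β-silyl ether
Conditions: TBSOTf, 2,6-lutidine, CH2Cl2, 0 °C
Reagents that add atoms: tert-butyldimethylsilyl trifluoromethanesulfonate, CC(C)(C)[Si](C)(C)OS(=O)(=O)C(F)(F)F
Why: Silylation of the hindered axial secondary alcohol with the silyl triflate; this also blocks translactonisation to C7.

Step 8
Reactants: 13 1β-silyl ether
Product: 16 8,9-unsaturated spirolactone, via selenide 14 (not isolated), via selenoxide 15 (not isolated)
Conditions: LiN(i-Pr)2, THF, −78 °C; PhSeBr; then H2O2, pyridine, CH2Cl2, 0 °C → rt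
Reagents that add atoms: none
Why: Kinetic enolisation at the unhindered C8 methylene of the δ-lactone (H5 of the γ-lactone is flanked by two quaternary carbons), selenenylation and selenoxide syn-elimination, for which only the C9 hydrogens are available.

Step 9
Reactants: 16 8,9-unsaturated spirolactone; 17 1,1-dimethoxyethene
Product: 18 cis-fused cyclobutane ketal (C11 ketal on C9; C14 on C8)
Conditions: hν (300 nm, Pyrex), acetone–MeCN, 0 °C, 17 (10 equiv)
Reagents that add atoms: none
Why: Sensitised enone–alkene [2+2] photocycloaddition: the ketene acetal adds head-to-tail (acetal carbon to the β-carbon C9), the four-membered ring enforces cis fusion at C8/C9, and addition on the lactone face next to C1 (axial siloxy group turned away) rather than next to the C5 branch sets C9.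

Step 10
Reactants: 18 cyclobutane ketal; 19 propargyl bromide
Product: 20 8-propargyl cyclobutane ketal
Conditions: LiN(i-Pr)2, THF–DMPU, −78 °C; then 19, −78 → −20 °C
Reagents that add atoms: none
Why: Alkylation of the lactone enolate at the ring-fusion carbon C8; only the cis-fused bicyclo[4.2.0] product is accessible, so the propargyl group ends up cis to H9 and the quaternary C8 has the required configuration.

Step 11
Reactants: 20 8-propargyl cyclobutane ketal
Product: 21 cyclobutanone
Conditions: TsOH·H2O (cat.), acetone–H2O, 40 °C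
Reagents that add atoms: water, O
Why: Acid hydrolysis of the dimethyl ketal; lactones, alkyne and the hindered silyl ether tolerate mild aqueous acid.

Step 12
Reactants: 21 cyclobutanone
Product: 23 cyclopentenyl trimethylsilyl ether (C11(OSiMe3)=C13), via β-keto silane 22 (not isolated)
Conditions: Me3SiCHN2, Sc(OTf)3 (10 mol %), toluene, 0 °C → rt
Reagents that add atoms: trimethylsilyldiazomethane, C[Si](C)(C)C=[N+]=[N-]
Why: Lewis acid-catalysed diazoalkane homologation (Tiffeneau–Demjanov type): the C14 methylene migrates in preference to the hindered tertiary C9, and 1,3-Brook shift of the α-silyl ketone gives the enol silane toward the new carbon C13.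

Step 13
Reactants: 23 cyclopentenyl trimethylsilyl ether
Product: 24 siloxycyclopropane (1-siloxybicyclo[3.1.0]hexane unit C11, C12, C13)
Conditions: Et2Zn, CH2I2, CH2Cl2, 0 °C → rt
Reagents that add atoms: diiodomethane, ICI
Why: Furukawa–Simmons–Smith cyclopropanation of the electron-rich enol ether on the convex face (that of H9 and the propargyl group, anti to C10); both new stereocentres are erased in step 14.

Step 14
Reactants: 24 siloxycyclopropane
Product: 25 bicyclo[3.2.1]octanone (C11 ketone, C16 exo-methylene)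
Conditions: Fe(NO3)3·9H2O (2.5 equiv), 1,4-cyclohexadiene (10 equiv), DMF, 0 °C → rt
Reagents that add atoms: none
Why: Trivalent iron oxidises the siloxycyclopropane by single-electron transfer and, after loss of the silyl group, the cyclopropyloxy radical undergoes β-scission of the internal C11–C13 bond, so that the five-membered ring grows to the six-membered ring C with the C11 ketone and a secondary radical at C13 (external C11–C12 cleavage would funnel into the same radical through the Dowd–Beckwith 1,2-acyl shift). The C13 radical closes ring D by 5-exo-dig addition to the alkyne on C8 (bridged mode) and the vinyl radical takes hydrogen from 1,4-cyclohexadiene to leave the C16 exo-methylene. The closest known reaction type is the ring expansion–5-exo cyclisation of bicyclic siloxycyclopropanes with Fe(NO3)3 or FeCl3; bridged 5-exo-dig closures of cyclohexyl radicals onto 3-propargyl groups are standard in kaurane and gibberellin work. The only new stereocentre, C13, is controlled by C8: the propargyl arm can reach C13 only across the face of ring C on which it stands, in the conformer with the arm axial. The step needs internal bond cleavage and cyclisation faster than hydrogen transfer to, or oxidation of, the C13 radical; strain release and the stability of the secondary ring-expanded radical secure the first, the intramolecular rate and a modest diene concentration the second.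

Step 15
Reactants: 25 bicyclo[3.2.1]octanone
Product: 26 11α-alcohol
Conditions: SmI2, THF–H2O, 0 °C
Reagents that add atoms: none
Why: Ketyl reduction with protonation under thermodynamic control places the hydroxyl equatorial on ring C, on the face away from the C15–C16 bridge (11α); hydride-type attack from the bridge side would give the same epimer, since the other face is blocked by the axial C10.

Step 16
Reactants: 26 11α-alcohol
Product: 27 1,11-bis-silyl ether
Conditions: TBSOTf, 2,6-lutidine, CH2Cl2, 0 °C → rt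
Reagents that add atoms: tert-butyldimethylsilyl trifluoromethanesulfonate, CC(C)(C)[Si](C)(C)OS(=O)(=O)C(F)(F)F
Why: Silylation, so that only the lactol hydroxyl is acylated in step 18.

Step 17
Reactants: 27 1,11-bis-silyl ether
Product: 28 6,19-lactol
Conditions: i-Bu2AlH (1.2 equiv), CH2Cl2, −78 °C; aq. Rochelle salt
Reagents that add atoms: none
Why: Partial reduction of a lactone: the γ-lactone carbonyl on the tertiary C5 is reduced while the δ-lactone, pivalate-like on the quaternary bridgehead C8, is left.

Step 18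
Reactants: 28 6,19-lactol
Product: 29 6-acetate
Conditions: Ac2O, pyridine, DMAP (cat.), CH2Cl2, 0 °C
Reagents that add atoms: acetic anhydride, CC(=O)OC(C)=O
Why: Acylation of the lactol: the anomers interconvert by ring–chain tautomerism and the exo hydroxyl on the convex face of the cis-fused acetal reacts faster, giving the acetate trans to C10 as in the target.

Step 19
Reactants: 29 6-acetate
Product: 30 15-hydroxy-16-ene
Conditions: SeO2 (0.5 equiv), t-BuOOH, CH2Cl2, rt
Reagents that add atoms: selenium dioxide, O=[Se]=O (oxygen donor, kept in turnover by tert-butyl hydroperoxide, CC(C)(C)OO)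
Why: SeO2 allylic oxidation (ene reaction then [2,3]-shift) at C15, the only allylic methylene (C13 is a bridgehead); the C15 configuration is lost in step 20.

Step 20
Reactants: 30 15-hydroxy-16-ene
Product: 31 15-oxo-16-ene (bis-silyl ether of the target)
Conditions: Dess–Martin periodinane, NaHCO3, CH2Cl2, rt
Reagents that add atoms: none
Why: Dess–Martin oxidation of the allylic alcohol to the exo-methylene cyclopentanone under buffered, non-nucleophilic conditions.

Step 21
Reactants: 31 bis-silyl ether
Product: 32 target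
Conditions: HF·pyridine, THF–pyridine, 0 °C → rt
Reagents that add atoms: none
Why: Fluoride-mediated desilylation of both ethers under buffered acidic conditions that leave the anomeric acetate, the lactone and the enone intact.

**Compound list**
1 | methyl (E)-4-oxopent-2-enoate | CC(=O)/C=C/C(=O)OC | starting material
2 | methyl (2E)-4-(triisopropylsilyloxy)penta-2,4-dienoate | C=C(O[Si](C(C)C)(C(C)C)C(C)C)/C=C/C(=O)OC | intermediate
3 | methacrolein | CC(=C)C=O | starting material
4 | methyl (1S,6R)-6-formyl-6-methyl-3-(triisopropylsilyloxy)cyclohex-2-ene-1-carboxylate (ring A; C19 formyl and C6 ester cis, α) | C1=C(O[Si](C(C)C)(C(C)C)C(C)C)CC[C@@](C)(C=O)[C@H]1C(=O)OC | intermediate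
5 | C19 hydroxy ester from 4 | C1=C(O[Si](C(C)C)(C(C)C)C(C)C)CC[C@@](C)(CO)[C@H]1C(=O)OC | intermediate (not isolated)
6 | (3aR,7aS)-3a-methyl-6-(triisopropylsilyloxy)-3a,4,5,7a-tetrahydro-2-benzofuran-1(3H)-one (cis-fused 6,19-lactone, C1=C10 enol ether) | C1=C(O[Si](C(C)C)(C(C)C)C(C)C)CC[C@@]2(C)COC(=O)[C@H]21 | intermediate
7 | 10-(dimethoxymethyl) 1-ketone (C10 epimers) | COC(OC)C1C(=O)CC[C@@]2(C)COC(=O)[C@H]21 | intermediate (not isolated)
8 | 10-(hydroxymethylene) 1-ketone (α-formyl ketone) | O/C=C1\C(=O)CC[C@@]2(C)COC(=O)[C@H]21 | intermediate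
9 | methyl acrylate | C=CC(=O)OC | starting material
10 | 1-oxo-20-al with methyl propanoate chain on C10 (C9 β, C20 α) | O=C[C@@]1(CCC(=O)OC)C(=O)CC[C@@]2(C)COC(=O)[C@H]21 | intermediate
11 | 1β,20-diol methyl ester | OC[C@@]1(CCC(=O)OC)[C@H](O)CC[C@@]2(C)COC(=O)[C@H]21 | intermediate (not isolated)
12 | 1β-hydroxy spiro-7,20-lactone (6,19-lactone retained) | O=C1CC[C@]2(CO1)[C@H](O)CC[C@@]3(C)COC(=O)[C@H]32 | intermediate
13 | 1β-tert-butyldimethylsilyl ether of 12 | O=C1CC[C@]2(CO1)[C@H](O[Si](C)(C)C(C)(C)C)CC[C@@]3(C)COC(=O)[C@H]32 | intermediate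
14 | 8-phenylselanyl lactone (C8 epimers) | O=C1C([Se]c4ccccc4)C[C@]2(CO1)[C@H](O[Si](C)(C)C(C)(C)C)CC[C@@]3(C)COC(=O)[C@H]32 | intermediate (not isolated)
15 | selenoxide of 14 | O=C1C([Se](=O)c4ccccc4)C[C@]2(CO1)[C@H](O[Si](C)(C)C(C)(C)C)CC[C@@]3(C)COC(=O)[C@H]32 | intermediate (not isolated)
16 | 8,9-unsaturated spirolactone | O=C1C=C[C@]2(CO1)[C@H](O[Si](C)(C)C(C)(C)C)CC[C@@]3(C)COC(=O)[C@H]32 | intermediate
17 | 1,1-dimethoxyethene | C=C(OC)OC | starting material
18 | cyclobutane-fused lactone, C11 dimethyl ketal (H8 and H9 cis; C11 on the lactone face next to C1) | O=C1[C@H]2CC(OC)(OC)[C@H]2[C@]3(CO1)[C@H](O[Si](C)(C)C(C)(C)C)CC[C@@]4(C)COC(=O)[C@H]43 | intermediate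
19 | propargyl bromide | C#CCBr | starting material
20 | 8-propargyl derivative of 18 (propargyl cis to H9) | O=C1[C@@]2(CC#C)CC(OC)(OC)[C@H]2[C@]3(CO1)[C@H](O[Si](C)(C)C(C)(C)C)CC[C@@]4(C)COC(=O)[C@H]43 | intermediate
21 | cyclobutanone (C11 ketone; ring C8, C9, C11, C14) | O=C1[C@@]2(CC#C)CC(=O)[C@H]2[C@]3(CO1)[C@H](O[Si](C)(C)C(C)(C)C)CC[C@@]4(C)COC(=O)[C@H]43 | intermediate
22 | 13-trimethylsilyl cyclopentanone (C13 epimers) | O=C1[C@@]2(CC#C)CC([Si](C)(C)C)C(=O)[C@H]2[C@]3(CO1)[C@H](O[Si](C)(C)C(C)(C)C)CC[C@@]4(C)COC(=O)[C@H]43 | intermediate (not isolated)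
23 | cyclopentenyl trimethylsilyl ether, C11(OSiMe3)=C13 | O=C1[C@@]2(CC#C)CC=C(O[Si](C)(C)C)[C@H]2[C@]3(CO1)[C@H](O[Si](C)(C)C(C)(C)C)CC[C@@]4(C)COC(=O)[C@H]43 | intermediate
24 | siloxycyclopropane (C12 cis to H9 and to the propargyl group) | O=C1[C@@]2(CC#C)C[C@@H]3C[C@]3(O[Si](C)(C)C)[C@H]2[C@]4(CO1)[C@H](O[Si](C)(C)C(C)(C)C)CC[C@@]5(C)COC(=O)[C@H]54 | intermediate
25 | 1β-silyloxy-11-oxo-16-ene 7,20:6,19-dilactone (bicyclo[3.2.1]octane formed) | C=C1C[C@]23C[C@H]1CC(=O)[C@H]2[C@]1(COC3=O)[C@H](O[Si](C)(C)C(C)(C)C)CC[C@@]2(C)COC(=O)[C@H]21 | intermediate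
26 | 11α-alcohol | C=C1C[C@]23C[C@H]1C[C@@H](O)[C@H]2[C@]1(COC3=O)[C@H](O[Si](C)(C)C(C)(C)C)CC[C@@]2(C)COC(=O)[C@H]21 | intermediate
27 | 1β,11α-bis-silyl ether | C=C1C[C@]23C[C@H]1C[C@@H](O[Si](C)(C)C(C)(C)C)[C@H]2[C@]1(COC3=O)[C@H](O[Si](C)(C)C(C)(C)C)CC[C@@]2(C)COC(=O)[C@H]21 | intermediate
28 | 6,19-lactol (anomers) | C=C1C[C@]23C[C@H]1C[C@@H](O[Si](C)(C)C(C)(C)C)[C@H]2[C@]1(COC3=O)[C@H](O[Si](C)(C)C(C)(C)C)CC[C@@]2(C)COC(O)[C@H]21 | intermediate
29 | 6-acetate (acetoxy exo, trans to C10) | C=C1C[C@]23C[C@H]1C[C@@H](O[Si](C)(C)C(C)(C)C)[C@H]2[C@]1(COC3=O)[C@H](O[Si](C)(C)C(C)(C)C)CC[C@@]2(C)CO[C@H](OC(C)=O)[C@H]21 | intermediate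
30 | 15-alcohol (C15 epimers) | C=C1C(O)[C@]23C[C@H]1C[C@@H](O[Si](C)(C)C(C)(C)C)[C@H]2[C@]1(COC3=O)[C@H](O[Si](C)(C)C(C)(C)C)CC[C@@]2(C)CO[C@H](OC(C)=O)[C@H]21 | intermediate
31 | 15-ketone, bis-silyl ether of the target | C=C1C(=O)[C@]23C[C@H]1C[C@@H](O[Si](C)(C)C(C)(C)C)[C@H]2[C@]1(COC3=O)[C@H](O[Si](C)(C)C(C)(C)C)CC[C@@]2(C)CO[C@H](OC(C)=O)[C@H]21 | intermediate
32 | target | C=C1C(=O)[C@]23C[C@H]1C[C@@H](O)[C@H]2[C@]1(COC3=O)[C@H](O)CC[C@@]2(C)CO[C@H](OC(C)=O)[C@H]21 | target

**Count.** Total steps: 21. Longest linear sequence: 21 (fully linear from 1).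

**Steps most likely to fail**

Step 14. The C13 radical may be reduced by the diene or oxidised by iron before it closes onto the alkyne, giving the monocyclic ring-expanded ketone or enone. Fallback from 24, returning at 25: FeCl3 in DMF opens the siloxycyclopropane to β-chloro ketone F1 and NaOAc in MeOH eliminates HCl (Saegusa–Ito ring expansion) to cyclohexenone F2, in which C13 is the β-carbon. Bu3SnH and AIBN in benzene at 80 °C add a stannyl radical to the alkyne, and the vinyl radical closes 5-exo onto C13 to give vinylstannane F3. Protodestannylation with HCl in CH2Cl2 gives 25.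

Step 5. The acrylate may attack the concave face of the enolate, or the adduct may lose its formyl group by retro-Claisen cleavage. Fallback from 6, returning at 12, in which the quaternary centre is made by a radical instead of an enolate: Eschenmoser's salt converts 6 into Mannich base F4, MeI gives methiodide F5 and NaHCO3 eliminates it to α-methylene ketone F6. Luche reduction (NaBH4, CeCl3) gives the equatorial 1α allylic alcohol F7, which is silylated (TBSCl, imidazole) to silyl ether F8 and epoxidised with mCPBA to spiro-epoxide F9. Cp2TiCl (trivalent titanium, from Cp2TiCl2 and Zn) opens the epoxide to the C10 radical, which adds to 2,2,2-trifluoroethyl acrylate anti to the axial C19 methylene; the alkoxide lactonises to spirolactone F10. Bu4NF frees alcohol F11, Dess–Martin oxidation gives keto lactone F12, and K[HB(s-Bu)3] (equatorial attack beside the quaternary centre) gives the axial 1β alcohol 12.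

Step 17. The hydride may also attack the δ-lactone, or over-reduce the lactol to the diol. Fallback from 27, returning at 28: MeNH(OMe)·HCl and AlMe3 open the less hindered γ-lactone to hydroxy Weinreb amide F13; Cp2Zr(H)Cl reduces the amide, not the lactone, to the aldehyde, which closes with the C19 hydroxyl to lactol 28.

**Further compounds**
F1 | step 14 | 13-chloro-11-oxo ring-expanded lactone (C13 epimers) | O=C1[C@@]2(CC#C)CC(Cl)CC(=O)[C@H]2[C@]3(CO1)[C@H](O[Si](C)(C)C(C)(C)C)CC[C@@]4(C)COC(=O)[C@H]43
F2 | step 14 | 11-oxo-12-ene (cyclohexenone) with 8-propargyl group | O=C1[C@@]2(CC#C)CC=CC(=O)[C@H]2[C@]3(CO1)[C@H](O[Si](C)(C)C(C)(C)C)CC[C@@]4(C)COC(=O)[C@H]43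
F3 | step 14 | 17-tributylstannyl derivative of 25 | CCCC[Sn](CCCC)(CCCC)C=C1C[C@]23C[C@H]1CC(=O)[C@H]2[C@]1(COC3=O)[C@H](O[Si](C)(C)C(C)(C)C)CC[C@@]2(C)COC(=O)[C@H]21
F4 | step 5 | 10-(dimethylaminomethyl) 1-ketone (Mannich base) | CN(C)CC1C(=O)CC[C@@]2(C)COC(=O)[C@H]21
F5 | step 5 | methiodide of F4 | C[N+](C)(C)CC1C(=O)CC[C@@]2(C)COC(=O)[C@H]21.[I-]
F6 | step 5 | 10(20)-methylene 1-ketone | C=C1C(=O)CC[C@@]2(C)COC(=O)[C@H]21
F7 | step 5 | 1α allylic alcohol | C=C1[C@@H](O)CC[C@@]2(C)COC(=O)[C@H]21
F8 | step 5 | 1α silyl ether | C=C1[C@@H](O[Si](C)(C)C(C)(C)C)CC[C@@]2(C)COC(=O)[C@H]21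
F9 | step 5 | 10,20-spiro-epoxide | C1O[C@@]12[C@@H](O[Si](C)(C)C(C)(C)C)CC[C@@]3(C)COC(=O)[C@H]32
F10 | step 5 | 1α-silyloxy spirolactone | O=C1CC[C@]2(CO1)[C@@H](O[Si](C)(C)C(C)(C)C)CC[C@@]3(C)COC(=O)[C@H]32
F11 | step 5 | 1α-hydroxy spirolactone | O=C1CC[C@]2(CO1)[C@@H](O)CC[C@@]3(C)COC(=O)[C@H]32
F12 | step 5 | 1-oxo spirolactone | O=C1CC[C@]2(CO1)C(=O)CC[C@@]3(C)COC(=O)[C@H]32
F13 | step 17 | 19-hydroxy C6 N-methoxy-N-methylamide | C=C1C[C@]23C[C@H]1C[C@@H](O[Si](C)(C)C(C)(C)C)[C@H]2[C@]1(COC3=O)[C@H](O[Si](C)(C)C(C)(C)C)CC[C@@](C)(CO)[C@H]1C(=O)N(C)OC
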